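**Retrosynthetic overview**
1. Target ⇒ its methyl ether (BBr3). C4–Br ⇒ C4–NH2 (Sandmeyer). C3–Br and C5–Br ⇒ ortho-bromination steered by that NH2. NH2 ⇒ NO2.
2. Key disconnection: ring A of 2-(2,4-dibromophenoxy)-4-nitrophenol is opened at C2–C3 (intermolecular aldol condensation) and at C5–C6 (ring-closing aldol condensation) ⇒ 1-(2,4-dibromophenoxy)propan-2-one + sodium nitromalonaldehyde.
3. Aryloxyacetone ⇒ 2,4-dibromophenol + chloroacetone (Williamson). Sodium nitromalonaldehyde ⇒ mucobromic acid + NaNO2.
4. Ring order: ring B is bought with both bromines in place. Ring A is the only ring formed (step 3); it is born with O at C1, OAr at C2 and N at C4, and is brominated afterwards.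

Assumption: the SMILES holds no stereocentre and the diaryl ether axis rotates freely, so the target is achiral and is made as the one compound drawn; ring A = phenol ring (C1 OH, C2 OAr, C3–C5 Br, C6 H), ring B = 2,4-dibromophenyl ring.

**Step 1**
Reactants: 1 2,4-dibromophenol; 2 chloroacetone (1-chloropropan-2-one)
Product: 3 1-(2,4-dibromophenoxy)propan-2-one
Conditions: K2CO3 (1.5 equiv), acetone, reflux, 8 h
Reagents that add atoms: none
Why: Williamson ether synthesis, in which K2CO3 fully deprotonates the acidic phenol and the phenoxide displaces the activated primary chloride of the α-halo ketone by SN2, with no stereocentre formed.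

**Step 2**
Reactants: 4 mucobromic acid ((Z)-2,3-dibromo-4-oxobut-2-enoic acid)
Product: 5 sodium nitromalonaldehyde monohydrate (sodium salt of 2-nitropropanedial)
Conditions: NaNO2 (3.7 equiv), H2O/EtOH, 54 °C; then 0 °C, filter, recrystallise from aq EtOH (salt is impact- and heat-sensitive: small batches, shield)
Reagents that add atoms: sodium nitrite, [Na+].[O-]N=O; water, O
Why: Conjugate addition–elimination of nitrite replaces the bromine β to the carboxyl carbonyl, the second vinyl bromide is hydrolysed to an α-keto acid that loses CO2, and the stabilised nitro-dialdehyde anion crystallises as its sodium salt in a long-established preparation (about 40%) that creates no stereocentre.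

**Step 3 (key step)**
Reactants: 3 1-(2,4-dibromophenoxy)propan-2-one; 5 sodium nitromalonaldehyde monohydrate
Product: 8 2-(2,4-dibromophenoxy)-4-nitrophenol, via open-chain enal sodium salt 6 (not isolated), via sodium 2-(2,4-dibromophenoxy)-4-nitrophenolate 7 (not isolated)
Conditions: NaOH (1.2 equiv), H2O/EtOH, 0 °C → rt, 3 d, dark; then 2 M HCl to pH 2
Reagents that add atoms: none
Why: In the classical nitromalonaldehyde–ketone synthesis of 4-nitrophenols, an intermolecular aldol condensation of the more acidic ArOCH2 carbon of 3 with one formyl group of 5 makes the C2–C3 bond, the methyl group closes C5–C6 by an intramolecular aldol condensation, and loss of the second water gives the aromatic nitrophenolate as thermodynamic sink, so that only one regioisomer can form (both α-carbons of the ketone end up in the ring) and no stereocentre arises.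

**Step 4**
Reactants: 8 2-(2,4-dibromophenoxy)-4-nitrophenol
Product: 9 2-(2,4-dibromophenoxy)-1-methoxy-4-nitrobenzene
Conditions: MeI (1.5 equiv), K2CO3 (2 equiv), DMF, rt, 12 h
Reagents that add atoms: iodomethane, CI
Why: Williamson O-methylation of the acidic nitrophenol caps the OH, which would otherwise steer bromine to C6 and make the later aminophenol prone to quinone imine formation.

**Step 5**
Reactants: 9 2-(2,4-dibromophenoxy)-1-methoxy-4-nitrobenzene
Product: 10 3-(2,4-dibromophenoxy)-4-methoxyaniline
Conditions: Fe powder (5 equiv), NH4Cl, EtOH/H2O 4:1, 80 °C, 2 h; filter through Celite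
Reagents that add atoms: none
Why: Béchamp-type electron-transfer reduction by zerovalent iron at near-neutral pH converts ArNO2 into ArNH2 and leaves the aryl bromides and both ethers untouched, whereas catalytic hydrogenation would risk hydrodebromination.

**Step 6**
Reactants: 10 3-(2,4-dibromophenoxy)-4-methoxyaniline
Product: 12 2,6-dibromo-3-(2,4-dibromophenoxy)-4-methoxyaniline, via 2-bromo-5-(2,4-dibromophenoxy)-4-methoxyaniline 11 (not isolated)
Conditions: NBS (2.1 equiv), MeCN, 0 °C → rt, dark, 3 h
Reagents that add atoms: N-bromosuccinimide, O=C1CCC(=O)N1Br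
Why: In this electrophilic aromatic bromination the free NH2 is by far the strongest donor, so bromine enters its two ortho positions, first ring A C5 (also para to OAr) and then C3 (also ortho to OAr), while C6 is meta to NH2 and wedged between OMe and Br, and ring B is deactivated by its two bromines.

**Step 7**
Reactants: 12 2,6-dibromo-3-(2,4-dibromophenoxy)-4-methoxyaniline
Product: 14 1,2,3-tribromo-4-(2,4-dibromophenoxy)-5-methoxybenzene, via arenediazonium hydrogensulfate 13 (not isolated)
Conditions: NaNO2 (1.2 equiv), conc. H2SO4, AcOH, 0–10 °C, 1 h; then CuBr (0.5 equiv), 48% aq HBr, 0 → 70 °C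
Reagents that add atoms: hydrogen bromide, Br (the new C4 bromine); sodium nitrite, [Na+].[O-]N=O (outer N of 13 only, leaves as N2); sulfuric acid, OS(=O)(=O)O (counter-ion of 13 only)
Why: In this Sandmeyer reaction nitrosylsulfuric acid diazotises even the weakly basic, doubly ortho-substituted aniline, CuBr (regenerated in the cycle) replaces N2 by Br through single-electron transfer at exactly the carbon that bore nitrogen, and the HBr medium makes any halide exchange ortho to the diazonium group degenerate.

**Step 8**
Reactants: 14 1,2,3-tribromo-4-(2,4-dibromophenoxy)-5-methoxybenzene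
Product: 16 3,4,5-tribromo-2-(2,4-dibromophenoxy)phenol, via aryloxydibromoborane 15 (not isolated)
Conditions: BBr3 (3 equiv, 1 M in CH2Cl2), CH2Cl2, −78 °C → rt, 12 h; then ice/H2O
Reagents that add atoms: boron tribromide, BrB(Br)Br (its B and Br are held by 15 only, none reaches 16)
Why: In this Lewis-acid ether cleavage BBr3 binds the methoxy oxygen and bromide attacks the methyl carbon by SN2 to give MeBr and borate 15, which water hydrolyses to the phenol, while the diaryl ether offers no sp3 carbon for attack and the aryl bromides are inert.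

**Compound list**
1 | 2,4-dibromophenol | Oc1ccc(Br)cc1Br | starting material
2 | chloroacetone (1-chloropropan-2-one) | CC(=O)CCl | starting material
3 | 1-(2,4-dibromophenoxy)propan-2-one | CC(=O)COc1ccc(Br)cc1Br | intermediate
4 | mucobromic acid, (Z)-2,3-dibromo-4-oxobut-2-enoic acid | O=C/C(Br)=C(Br)\C(=O)O | starting material
5 | sodium nitromalonaldehyde monohydrate (sodium salt of 2-nitropropanedial) | [Na+].O=C[C-](C=O)[N+](=O)[O-].O | intermediate
6 | sodium salt of (E)-4-(2,4-dibromophenoxy)-2-nitro-5-oxohex-3-enal, open-chain aldol condensation product, delocalised anion, geometry labile and drawn as the isomer that can close (not isolated) | [Na+].CC(=O)/C(Oc1ccc(Br)cc1Br)=C\[C-](C=O)[N+](=O)[O-] | intermediate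
7 | sodium 2-(2,4-dibromophenoxy)-4-nitrophenolate (not isolated) | [Na+].[O-]c1ccc([N+](=O)[O-])cc1Oc1ccc(Br)cc1Br | intermediate
8 | 2-(2,4-dibromophenoxy)-4-nitrophenol | Oc1ccc([N+](=O)[O-])cc1Oc1ccc(Br)cc1Br | intermediate
9 | 2-(2,4-dibromophenoxy)-1-methoxy-4-nitrobenzene | COc1ccc([N+](=O)[O-])cc1Oc1ccc(Br)cc1Br | intermediate
10 | 3-(2,4-dibromophenoxy)-4-methoxyaniline | COc1ccc(N)cc1Oc1ccc(Br)cc1Br | intermediate
11 | 2-bromo-5-(2,4-dibromophenoxy)-4-methoxyaniline (not isolated) | COc1cc(Br)c(N)cc1Oc1ccc(Br)cc1Br | intermediate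
12 | 2,6-dibromo-3-(2,4-dibromophenoxy)-4-methoxyaniline | COc1cc(Br)c(N)c(Br)c1Oc1ccc(Br)cc1Br | intermediate
13 | 2,6-dibromo-3-(2,4-dibromophenoxy)-4-methoxybenzenediazonium hydrogensulfate (not isolated) | COc1cc(Br)c([N+]#N)c(Br)c1Oc1ccc(Br)cc1Br.OS(=O)(=O)[O-] | intermediate
14 | 1,2,3-tribromo-4-(2,4-dibromophenoxy)-5-methoxybenzene | COc1cc(Br)c(Br)c(Br)c1Oc1ccc(Br)cc1Br | intermediate
15 | dibromo[3,4,5-tribromo-2-(2,4-dibromophenoxy)phenoxy]borane (not isolated) | BrB(Br)Oc1cc(Br)c(Br)c(Br)c1Oc1ccc(Br)cc1Br | intermediate
16 | 3,4,5-tribromo-2-(2,4-dibromophenoxy)phenol (achiral) | Oc1cc(Br)c(Br)c(Br)c1Oc1ccc(Br)cc1Br | target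

**Step count**
Total steps: 8.
Longest linear sequence: 7 (steps 1, 3, 4, 5, 6, 7, 8). Step 2 is a one-step side branch that joins at step 3.

**Three steps most likely to fail**

Step 3 (ring A construction). The formyl groups of the anionic dialdehyde are weak electrophiles. Ketone 3 can therefore self-condense, or lose phenoxide, during the long reaction time. If so, ring A is taken ready-made and the diaryl ether bond is formed by cross-coupling. The fallback sets out from 1. It is O-arylated with commercial (2-methoxy-5-nitrophenyl)boronic acid in a Chan–Lam coupling (Cu(OAc)2, 1 equiv, re-oxidised by air; pyridine; 4 Å molecular sieves; CH2Cl2; rt). Aryl bromides do not react with divalent copper at rt. The fallback comes back to the route at 9 and replaces steps 1–4. It makes no compound outside the list (F0).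

Step 6 (double bromination). The electron-rich anisidine 10 may be oxidised by NBS, the hindered C3 position may react sluggishly, or bromine may enter C6. If so, the donor OMe is exchanged for an electron-poor sulfonate for the whole end game. This tames the ring towards oxidation and shuts down C6.
The fallback sets out from 8. MsCl, Et3N, CH2Cl2, 0 °C gives 2-(2,4-dibromophenoxy)-4-nitrophenyl methanesulfonate F1. Fe, NH4Cl, EtOH/H2O, 80 °C gives 4-amino-2-(2,4-dibromophenoxy)phenyl methanesulfonate F2. NBS (2.1 equiv), DMF, rt leads through 4-amino-5-bromo-2-(2,4-dibromophenoxy)phenyl methanesulfonate F3 to 4-amino-3,5-dibromo-2-(2,4-dibromophenoxy)phenyl methanesulfonate F4.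
Diazotisation as in step 7 gives 2,6-dibromo-3-(2,4-dibromophenoxy)-4-(methylsulfonyloxy)benzenediazonium hydrogensulfate F5. CuBr/HBr turns it into 3,4,5-tribromo-2-(2,4-dibromophenoxy)phenyl methanesulfonate F6. NaOH, MeOH/THF, 50 °C cleaves the S–O bond to sodium 3,4,5-tribromo-2-(2,4-dibromophenoxy)phenolate F7. HCl then gives 16, where the fallback comes back to the route. Steps 4–8 are replaced.

Step 7 (Sandmeyer on a weakly basic aniline flanked by two bromines). Diazotisation in aqueous acid may be incomplete, or phenol and reduction products may dominate. If so, diazotisation and bromine transfer are separated and water is excluded. The fallback sets out from 12. NOBF4, MeCN, −20 → 0 °C, then Et2O, precipitates 2,6-dibromo-3-(2,4-dibromophenoxy)-4-methoxybenzenediazonium tetrafluoroborate F8, which is filtered off and checked. Treatment with KBr (2 equiv), CuBr and CuBr2 (5 mol % each), 1,10-phenanthroline (10 mol %) and dibenzo-18-crown-6 (10 mol %) in MeCN at rt then gives 14, where the fallback comes back to the route.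

**Further compounds**
F0 | step 3 | none | none
F1 | step 6 | 2-(2,4-dibromophenoxy)-4-nitrophenyl methanesulfonate | CS(=O)(=O)Oc1ccc([N+](=O)[O-])cc1Oc1ccc(Br)cc1Br
F2 | step 6 | 4-amino-2-(2,4-dibromophenoxy)phenyl methanesulfonate | CS(=O)(=O)Oc1ccc(N)cc1Oc1ccc(Br)cc1Br
F3 | step 6 | 4-amino-5-bromo-2-(2,4-dibromophenoxy)phenyl methanesulfonate | CS(=O)(=O)Oc1cc(Br)c(N)cc1Oc1ccc(Br)cc1Br
F4 | step 6 | 4-amino-3,5-dibromo-2-(2,4-dibromophenoxy)phenyl methanesulfonate | CS(=O)(=O)Oc1cc(Br)c(N)c(Br)c1Oc1ccc(Br)cc1Br
F5 | step 6 | 2,6-dibromo-3-(2,4-dibromophenoxy)-4-(methylsulfonyloxy)benzenediazonium hydrogensulfate | CS(=O)(=O)Oc1cc(Br)c([N+]#N)c(Br)c1Oc1ccc(Br)cc1Br.OS(=O)(=O)[O-]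
F6 | step 6 | 3,4,5-tribromo-2-(2,4-dibromophenoxy)phenyl methanesulfonate | CS(=O)(=O)Oc1cc(Br)c(Br)c(Br)c1Oc1ccc(Br)cc1Br
F7 | step 6 | sodium 3,4,5-tribromo-2-(2,4-dibromophenoxy)phenolate | [Na+].[O-]c1cc(Br)c(Br)c(Br)c1Oc1ccc(Br)cc1Br
F8 | step 7 | 2,6-dibromo-3-(2,4-dibromophenoxy)-4-methoxybenzenediazonium tetrafluoroborate | COc1cc(Br)c([N+]#N)c(Br)c1Oc1ccc(Br)cc1Br.F[B-](F)(F)F
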